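**Plan**

1. Labels used throughout: oxolane O1, C2 (aryl), C3 (methyl), C4, C5 (CH2); C7′ is the exocyclic carbinol carbon. The target is 2S,3S,4R,7′R (2,3-trans, 3,4-cis).
2. Cuts: C7′–O together with C4–H (syn hydroboration of an (E)-4-arylidene oxolane); ring bond C4–C5 (5-exo-dig carbolithiation of the aryl alkyne C4≡C7′ by an O1–CH2–Li group); O1–C5; C2–C3 (veratraldehyde plus a chiral allenylzinc).
3. Forward: the four carbons of (R)-but-3-yn-2-ol become CH3, C3, C4 and C7′. The aryl group is put on C7′, C3 is joined to C2, O1 is armed with CH2SnBu3, the only ring is closed by C4–C5, and H/OH are then added across C4=C7′.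
4. Enabling feature: C5 is an unsubstituted CH2 between O1 and C4, and C4 carries a benzylic carbinol carbon. O1–C5 can therefore be an alkoxymethyl carbanion and C4/C7′ an aryl alkyne, whose 3,4-dimethoxyphenyl group activates the triple bond and stabilizes the vinyl anion.
5. Stereochemistry: the one bought centre is relayed through an allenylzinc into C2 and C3 (anti). Two consecutive syn additions to the triple bond (C–Li, then H–B) tie C7′ to C4, and the C3 methyl group selects the face (3,4-cis).
6. Six steps, no protecting groups.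

Key step: step 5

Remark: metal or boron alkoxides of numbered alcohols that exist before work-up are treated as the alcohol itself; tributyl(iodomethyl)stannane is taken as a purchasable reagent.

**Route**

Step 1
Reactants: 1 (R)-but-3-yn-2-ol; 2 4-iodo-1,2-dimethoxybenzene
Product: 3 (2R)-4-(3,4-dimethoxyphenyl)but-3-yn-2-ol
Conditions: PdCl2(PPh3)2 (2 mol %), CuI (4 mol %), Et3N, THF, rt
Reagents that add atoms: none
Why: Sonogashira coupling of the aryl iodide with the terminal alkyne; the carbinol stereocentre is not involved and the free hydroxyl group is tolerated.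

Step 2
Reactants: 3 (2R)-4-(3,4-dimethoxyphenyl)but-3-yn-2-ol
Product: 4 (2R)-4-(3,4-dimethoxyphenyl)but-3-yn-2-yl methanesulfonate
Conditions: MsCl, Et3N, CH2Cl2, −78 °C; used crude
Reagents that add atoms: methanesulfonyl chloride, CS(=O)(=O)Cl
Why: Sulfonylation at oxygen leaves the C–O bond and hence the (R) configuration intact; the labile propargylic mesylate is kept cold and used without purification.

Step 3
Reactants: 4 (2R)-4-(3,4-dimethoxyphenyl)but-3-yn-2-yl methanesulfonate; 5 3,4-dimethoxybenzaldehyde
Product: 7 (1S,2S)-1,4-bis(3,4-dimethoxyphenyl)-2-methylbut-3-yn-1-ol, via allenyl(ethyl)zinc 6 (not isolated)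
Conditions: Pd(OAc)2 (5 mol %), PPh3 (5 mol %), Et2Zn (3 equiv), THF, −78 → −20 °C; aq NH4Cl
Reagents that add atoms: diethylzinc, CC[Zn]CC (ethylzinc group of 6 only; no atom of it remains in 7)
Why: Marshall–Tamaru propargylation, in which Pd(0) ionizes the mesylate anti (SN2′) to an allenylpalladium, diethylzinc transmetallates it with retention to the (P)-allenylzinc 6, and 6 adds to the aldehyde through a closed six-membered SE2′ transition state (new bond syn to zinc, aldehyde aryl group anti to the allenyl methyl group), so that the bought centre is relayed into C3 (S) and C2 (S) of the anti adduct.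

Step 4
Reactants: 7 (1S,2S)-1,4-bis(3,4-dimethoxyphenyl)-2-methylbut-3-yn-1-ol
Product: 8 tributyl({[(1S,2S)-1,4-bis(3,4-dimethoxyphenyl)-2-methylbut-3-yn-1-yl]oxy}methyl)stannane
Conditions: KH (1.2 equiv), THF, 0 °C; Bu3SnCH2I (1.3 equiv), 0 °C → rt
Reagents that add atoms: tributyl(iodomethyl)stannane, CCCC[Sn](CCCC)(CCCC)CI
Why: Williamson etherification of the potassium alkoxide with the iodomethylstannane (the standard preparation of α-alkoxymethylstannanes), which touches no stereocentre; the temperature is kept low so that the alkoxide does not add to the aryl alkyne in a 5-endo-dig sense.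

Step 5
Reactants: 8 tributyl({[(1S,2S)-1,4-bis(3,4-dimethoxyphenyl)-2-methylbut-3-yn-1-yl]oxy}methyl)stannane
Product: 11 (2S,3S,4E)-2-(3,4-dimethoxyphenyl)-4-[(3,4-dimethoxyphenyl)methylidene]-3-methyloxolane, via alkoxymethyllithium 9 (not isolated), via vinyllithium 10 (not isolated)
Conditions: n-BuLi (1.1 equiv), THF, −78 → −40 °C; then MeOH, −78 °C; H2O work-up
Reagents that add atoms: n-butyllithium, [Li]CCCC (lithium of 9 and 10 only; no atom of it remains in 11)
Why: Tin–lithium exchange turns the O1–CH2–Sn group into the α-alkoxymethyllithium 9, whose C–Li bond adds syn across the C4≡C7′ triple bond to give the aryl-stabilized, O1-chelated vinyllithium 10, which is protonated with retention. The closest known reaction types are the anionic 5-exo-dig cyclization of 5-hexynyllithiums onto aryl alkynes and the cyclization of α-alkoxy organolithiums generated from stannanes. The oxolane is closed by the C4–C5 bond in the 5-exo-dig mode; the 6-endo mode is disfavoured because it would leave a non-benzylic vinyl anion. No sp3 centre is formed, but the syn addition fixes the E geometry of C4=C7′ (C5 and H cis, aryl cis to C3), which is the stereochemical information that step 6 turns into C4 and C7′. The step needs exchange and cyclization to outrun a [1,2]-Wittig shift of the benzylic C2 group and addition of butyllithium to the alkyne, which the low temperature and the activation of the alkyne by its aryl group should secure; C2 and C3 are not touched.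

Step 6
Reactants: 11 (2S,3S,4E)-2-(3,4-dimethoxyphenyl)-4-[(3,4-dimethoxyphenyl)methylidene]-3-methyloxolane
Product: 13 (R)-(3,4-dimethoxyphenyl)[(3R,4S,5S)-5-(3,4-dimethoxyphenyl)-4-methyloxolan-3-yl]methanol, via benzylic alkylborane 12 (not isolated)
Conditions: BH3·THF (2 equiv), THF, 0 °C → rt; then 3 M NaOH, 30 % H2O2, 0 °C → rt
Reagents that add atoms: borane (as its THF complex), B (boron of 12 only; 13 keeps one of its hydrogens); hydrogen peroxide, OO (carbinol oxygen of 13)
Why: Hydroboration–oxidation, a syn addition of H–B with boron on the less substituted, benzylic C7′ and hydrogen on C4, followed by C–B oxidation with retention; allylic 1,3-strain between the E-aryl group and C3 holds the C3 methyl group perpendicular to the alkene, so borane should add to the opposite face, which sets C4 (R) (side chain cis to the methyl group, trans to the C2 aryl group) and, through the E geometry, C7′ (R) in the same event.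

**Compound list**

1 | (R)-but-3-yn-2-ol | C[C@@H](O)C#C | starting material
2 | 4-iodo-1,2-dimethoxybenzene | COc1ccc(I)cc1OC | starting material
3 | (2R)-4-(3,4-dimethoxyphenyl)but-3-yn-2-ol | C[C@@H](O)C#Cc1ccc(OC)c(OC)c1 | intermediate
4 | (2R)-4-(3,4-dimethoxyphenyl)but-3-yn-2-yl methanesulfonate | C[C@@H](OS(C)(=O)=O)C#Cc1ccc(OC)c(OC)c1 | intermediate
5 | 3,4-dimethoxybenzaldehyde | COc1ccc(C=O)cc1OC | starting material
6 | ethyl[(P)-1-(3,4-dimethoxyphenyl)buta-1,2-dien-1-yl]zinc | C[CH]=[C@]=C([Zn]CC)c1ccc(OC)c(OC)c1 | intermediate (not isolated)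
7 | (1S,2S)-1,4-bis(3,4-dimethoxyphenyl)-2-methylbut-3-yn-1-ol | COc1ccc([C@@H](O)[C@@H](C)C#Cc2ccc(OC)c(OC)c2)cc1OC | intermediate
8 | tributyl({[(1S,2S)-1,4-bis(3,4-dimethoxyphenyl)-2-methylbut-3-yn-1-yl]oxy}methyl)stannane | COc1ccc([C@@H](OC[Sn](CCCC)(CCCC)CCCC)[C@@H](C)C#Cc2ccc(OC)c(OC)c2)cc1OC | intermediate
9 | ({[(1S,2S)-1,4-bis(3,4-dimethoxyphenyl)-2-methylbut-3-yn-1-yl]oxy}methyl)lithium | COc1ccc([C@@H](OC[Li])[C@@H](C)C#Cc2ccc(OC)c(OC)c2)cc1OC | intermediate (not isolated)
10 | {(E)-(3,4-dimethoxyphenyl)[(4S,5S)-5-(3,4-dimethoxyphenyl)-4-methyloxolan-3-ylidene]methyl}lithium | COc1ccc([C@H]2OC/C(=C(\[Li])c3ccc(OC)c(OC)c3)[C@@H]2C)cc1OC | intermediate (not isolated)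
11 | (2S,3S,4E)-2-(3,4-dimethoxyphenyl)-4-[(3,4-dimethoxyphenyl)methylidene]-3-methyloxolane | COc1ccc([C@H]2OC/C(=C/c3ccc(OC)c(OC)c3)[C@@H]2C)cc1OC | intermediate
12 | {(R)-(3,4-dimethoxyphenyl)[(3R,4S,5S)-5-(3,4-dimethoxyphenyl)-4-methyloxolan-3-yl]methyl}borane | COc1ccc([C@H]2OC[C@H]([C@@H](B)c3ccc(OC)c(OC)c3)[C@@H]2C)cc1OC | intermediate (not isolated)
13 | (R)-(3,4-dimethoxyphenyl)[(3R,4S,5S)-5-(3,4-dimethoxyphenyl)-4-methyloxolan-3-yl]methanol | COc1ccc([C@H]2OC[C@H]([C@@H](O)c3ccc(OC)c(OC)c3)[C@@H]2C)cc1OC | target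

**Count**

Total steps: 6. Longest linear sequence: 6 steps (1 → 3 → 4 → 7 → 8 → 11 → 13).

**Steps most likely to fail**

Step 5. After tin–lithium exchange the carbanion may rearrange by [1,2]-Wittig migration of the electron-rich benzylic C2 group faster than it adds to the alkyne, or the vinyllithium may partly invert before protonation and erode the E geometry. The fallback sets out from 7 and returns to 11; it makes the C4–C5 bond by cross-coupling and closes the ring at O1–C5. Alcohol 7 is silylated with 1,1,3,3-tetramethyldisilazane to the hydrosilyl ether F1. Platinum(0) catalysis (Karstedt catalyst) then effects intramolecular syn hydrosilylation in the 5-exo-dig mode to the oxasilolane F2, with silicon on C4 and hydrogen on C7′ cis to silicon. Iododesilylation with N-iodosuccinimide (retention) and hydrolytic work-up gives the vinyl iodide F3. Stille coupling with (tributylstannyl)methanol (Pd(PPh3)4, dioxane, 80 °C) gives the allylic diol F4. Mitsunobu cyclodehydration (PPh3, DIAD), with activation of the primary allylic hydroxyl group and attack by the C2 hydroxyl group with retention at C2, gives 11.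

Step 6. Boron may be delivered in part to C4, because the electron-rich aryl group opposes the steric preference, or borane may add in part to the methyl-bearing face. The fallback sets out from 11 and returns to 13; it sets C4 and C7′ in two separate events. Oxidative cleavage of the arylidene group of 11 (OsO4 cat., NaIO4, 2,6-lutidine, dioxane/H2O) gives the oxolanone F5. Wittig methylenation (Ph3P=CH2, THF, −78 → 0 °C) gives the methylidene oxolane F6. Hydroboration with 9-BBN, where boron can only go to the terminal carbon and hydrogen is delivered anti to the C3 methyl group, gives the B-alkyl-9-BBN F7, and NaOH/H2O2 then gives the primary alcohol F8. Dess–Martin oxidation (NaHCO3 buffer) gives the 3,4-cis aldehyde F9, which is used at once to avoid epimerization. Addition of 3,4-dimethoxyphenylmagnesium bromide (THF, −78 °C) under chelation/Felkin–Anh control, with magnesium bridging the aldehyde oxygen and O1 and attack opposite to C3, gives 13.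

Step 3. Ionization of the electron-rich propargylic mesylate or equilibration of the allenyl metal species may erode the enantiomeric purity, and the anti/syn discrimination with an aromatic aldehyde may be incomplete. The fallback sets out from 5 and returns to 7; it sets C2 and C3 by reagent-controlled crotylboration and builds the alkyne afterwards. Aldehyde 5 is treated with the (E)-crotyldiisopinocampheylborane derived from (+)-α-pinene (Si-face attack through a chair transition state, then NaOH/H2O2) to give the anti homoallylic alcohol F10. Silylation (TBSOTf, 2,6-lutidine) gives the silyl ether F11. Cleavage of the vinyl group (OsO4 cat., NaIO4, 2,6-lutidine) gives the aldehyde F12. Ohira–Bestmann homologation (K2CO3, MeOH, 0 °C) gives the terminal alkyne F13. Sonogashira coupling with 2 gives the silyl-protected diaryl alkyne F14, and desilylation with TBAF gives 7.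

**Further compounds**

F1 | step 5 | {[(1S,2S)-1,4-bis(3,4-dimethoxyphenyl)-2-methylbut-3-yn-1-yl]oxy}dimethylsilane | COc1ccc([C@@H](O[SiH](C)C)[C@@H](C)C#Cc2ccc(OC)c(OC)c2)cc1OC
F2 | step 5 | (3E,4R,5S)-5-(3,4-dimethoxyphenyl)-3-[(3,4-dimethoxyphenyl)methylidene]-2,2,4-trimethyl-1,2-oxasilolane | COc1ccc([C@H]2O[Si](C)(C)/C(=C/c3ccc(OC)c(OC)c3)[C@@H]2C)cc1OC
F3 | step 5 | (1S,2R,3E)-1,4-bis(3,4-dimethoxyphenyl)-3-iodo-2-methylbut-3-en-1-ol | COc1ccc([C@@H](O)[C@@H](C)/C(I)=C\c2ccc(OC)c(OC)c2)cc1OC
F4 | step 5 | (1S,2S,3E)-1,4-bis(3,4-dimethoxyphenyl)-3-(hydroxymethyl)-2-methylbut-3-en-1-ol | COc1ccc([C@@H](O)[C@@H](C)/C(CO)=C\c2ccc(OC)c(OC)c2)cc1OC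
F5 | step 6 | (4R,5S)-5-(3,4-dimethoxyphenyl)-4-methyloxolan-3-one | COc1ccc([C@H]2OCC(=O)[C@@H]2C)cc1OC
F6 | step 6 | (2S,3S)-2-(3,4-dimethoxyphenyl)-3-methyl-4-methylideneoxolane | COc1ccc([C@H]2OCC(=C)[C@@H]2C)cc1OC
F7 | step 6 | 9-{[(3R,4S,5S)-5-(3,4-dimethoxyphenyl)-4-methyloxolan-3-yl]methyl}-9-borabicyclo[3.3.1]nonane | COc1ccc([C@H]2OC[C@H](CB3C4CCCC3CCC4)[C@@H]2C)cc1OC
F8 | step 6 | [(3S,4S,5S)-5-(3,4-dimethoxyphenyl)-4-methyloxolan-3-yl]methanol | COc1ccc([C@H]2OC[C@H](CO)[C@@H]2C)cc1OC
F9 | step 6 | (3R,4S,5S)-5-(3,4-dimethoxyphenyl)-4-methyloxolane-3-carbaldehyde | COc1ccc([C@H]2OC[C@H](C=O)[C@@H]2C)cc1OC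
F10 | step 3 | (1S,2S)-1-(3,4-dimethoxyphenyl)-2-methylbut-3-en-1-ol | COc1ccc([C@@H](O)[C@@H](C)C=C)cc1OC
F11 | step 3 | tert-butyl{[(1S,2S)-1-(3,4-dimethoxyphenyl)-2-methylbut-3-en-1-yl]oxy}dimethylsilane | COc1ccc([C@@H](O[Si](C)(C)C(C)(C)C)[C@@H](C)C=C)cc1OC
F12 | step 3 | (2R,3S)-3-[(tert-butyldimethylsilyl)oxy]-3-(3,4-dimethoxyphenyl)-2-methylpropanal | COc1ccc([C@@H](O[Si](C)(C)C(C)(C)C)[C@@H](C)C=O)cc1OC
F13 | step 3 | tert-butyl{[(1S,2S)-1-(3,4-dimethoxyphenyl)-2-methylbut-3-yn-1-yl]oxy}dimethylsilane | COc1ccc([C@@H](O[Si](C)(C)C(C)(C)C)[C@@H](C)C#C)cc1OC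
F14 | step 3 | tert-butyl{[(1S,2S)-1,4-bis(3,4-dimethoxyphenyl)-2-methylbut-3-yn-1-yl]oxy}dimethylsilane | COc1ccc([C@@H](O[Si](C)(C)C(C)(C)C)[C@@H](C)C#Cc2ccc(OC)c(OC)c2)cc1OC
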